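(The runs are simulated for an exercise, noise included.)

- Start from 57%: the target read at 360 min in the north-east run, which is the flask asked about, while the south-west run, at −25 °C instead of −20 °C, reads 38%.

in all of them: starting material 2.8 M
- north-east: temperature −20 °C; the very flask that is asked about, followed so far
- south-west: temperature −25 °C; run made earlier
- flask: temperature −20 °C; time 6.0 h
- north-east (time / min: target / %, starting material / %): 30.0: 53, 1; 60.0: 58, 0; 150: 57, 0; 360: 57, 1
- south-west (time / min: target / %, starting material / %): 30.0: 40, 1; 60.0: 39, 2; 150: 38, 3; 360: 38, 0

(scatter of a reading: 2 percentage points)
- Wednesday's: change nothing and wait 3.0 h more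
- Monday's: at 6.0 h raise the temperature by 15 K, then wait 3.0 h
- Saturday's: at 6.0 h take out 90% of the target then present, then wait 3.0 h
- target that was removed still counts
- candidate steps: starting material -> intermediate; intermediate <-> isomer of the product; intermediate <-> target
* target, in percent of the starting material first charged, at 6.0 h
* what to do for the largest gain in target; "none" if nothing gains more than 2 percentage points (Wednesday's / Monday's / Saturday's / none)
* target present, with what was taken out counted in, in percent of the starting material first charged, after Monday's
* target present, with what was taken out counted in, in percent of the starting material first charged, after Saturday's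

- Compare two amounts, target and everything else the charge has become. In the north-east run starting material reads 1% by 30.0 min, and from 60.0 min on target reads between 57% and 58%, within the scatter of 2 percentage points.
- Take target over the rest of the charge as the plateau ratio: my reading is 1.33 at −20 °C and 0.613 at −25 °C.
- Expect about 57% now, and expect nothing from Wednesday's, since the north-east readings are flat.
- Suppose the plateau is an equilibrium, which is thermodynamic control. Then 15 K is 3 steps of the gap between the two runs, each step multiplying the ratio by the observed factor 2.16, and my ratio of 13.4 gives 93.1% target after Monday's.
- Let the remainder split again at the same share after Saturday's, and my total is 79.1%, less than my Monday figure.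
- The forecast gives 57% now, 88% after Monday's and 78% after Saturday's, and chooses Monday's. Its Monday figure is lower than mine, and it notes that “a frozen kinetic split can't be strictly excluded”.
- The flask gives 55.2% now, 88.4% after Monday's and 77.5% after Saturday's; the choice is Monday's, with gains of 33 points for it and 22 points for Saturday's.

    starting material → intermediate (k = 0.0102 s⁻¹, Ea = 77.0 kJ mol⁻¹)
    intermediate ⇌ isomer of the product (K = 2.40, k = 0.00688 s⁻¹, Ea = 80.0 kJ mol⁻¹, ΔH = −16.0 kJ mol⁻¹)
    intermediate ⇌ target (K = 4.19, k = 0.0134 s⁻¹, Ea = 75.0 kJ mol⁻¹, ΔH = 58.0 kJ mol⁻¹)
    (constants at −20 °C)

- In the flask, intermediate and target relax towards each other with a half-life of 0.696 min by their own step alone, both ways together, shorter than the 6.0 h of the run, and target stands at 55.2% at 36.0 min and 55.2% at 3600 min. The plateau ratio of the flask is 1.23, with 31.6% isomer of the product and 13.2% intermediate as the rest. Carried 3 steps down from my reading of 1.33, the ratio becomes 0.131, a target share of 11.6%; the neighbour flask at −35 °C holds 13.2% target.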